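**Retrosynthetic overview**

1. The only ring, the 42-membered lactone, is closed last (O41–C1) from a seco acid that carries a single free hydroxyl at C41.
2. The seco acid comes from a C6 bromide of the C6–C50 chain and 5-methyl-2H-pyran-2-one by a visible-light nickel/photoredox ring-opening coupling; it forms C5–C6 and releases the (2Z,4Z)-dienoic acid.
3. The chain comes from fragment A (C6–C21 alkyne), fragment B (C22–C37 epoxide), lithium acetylide (C38–C39) and fragment C (C40–C50 epoxide) by two alkyne/epoxide unions, then cis semi-hydrogenation.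
4. Fragments A and B are built by dithiane linchpin couplings of purchased epoxides; in A the O7/O11 TES ethers are cleaved selectively and the three unmasked ketones are reduced under hydroxyl direction (C9, C13, C17), in B the dithianes are reduced to CH2.
5. C17–C20 and C40–C43 come from (S)- and (R)-3-hydroxy-γ-butyrolactone by dianion methylation; C49 comes from (R)-propylene oxide.

Convention and assumption: carbon numbers C1–C50 are those of the macrolide (C1 lactone carbonyl, C41 lactone carbinol, C50 terminal methyl); TBS = tert-butyldimethylsilyl, TES = triethylsilyl, PMB = 4-methoxybenzyl; where a name gives no descriptor the SMILES fixes the configuration; every compound marked starting material is assumed purchasable.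

**Route**

Step 1
Reactants: 1 (S)-3-hydroxy-γ-butyrolactone
Product: 2 (3S,4S)-4-hydroxy-3-methyloxolan-2-one
Conditions: LiN(i-Pr)2 (2.2 equiv), THF, −78 to −40 °C; MeI, −78 to −30 °C; then H2O
Reagents that add atoms: iodomethane, `CI`
Why: Fráter–Seebach-type alkylation of the lactone dianion; MeI enters trans to the C19 alkoxide (substrate control), which is the 18,19-syn relationship of the open chain.

Step 2
Reactants: 2 (3S,4S)-4-hydroxy-3-methyloxolan-2-one
Product: 3 (3S,4S)-3-methyloxolane-2,4-diol (lactol)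
Conditions: i-Bu2AlH (2.3 equiv), CH2Cl2, −78 °C; then H2O
Reagents that add atoms: none
Why: Lactone-to-lactol half reduction stops at the aluminium hemiacetal at −78 °C and touches neither stereocentre.

Step 3
Reactants: 3 lactol
Product: 4 (2S,3S)-3-(1,3-dithian-2-yl)butane-1,2-diol
Conditions: HS(CH2)3SH, BF3·OEt2 (20 mol %), CH2Cl2, −20 to 0 °C
Reagents that add atoms: propane-1,3-dithiol, `SCCCS`
Why: Lewis-acid dithioacetalisation opens the lactol to the C17 dithiane (masked acyl anion) and frees the C19/C20 diol.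

Step 4
Reactants: 4 dithiane diol
Product: 5 2-[(2S,3S)-3,4-bis(TBS-oxy)butan-2-yl]-1,3-dithiane
Conditions: TBSOTf, 2,6-lutidine, CH2Cl2, 0 °C
Reagents that add atoms: tert-butyldimethylsilyl trifluoromethanesulfonate, `CC(C)(C)[Si](C)(C)OS(=O)(=O)C(F)(F)F`
Why: Silyl ether formation masks both hydroxyls for the organolithium step and for the later selective TES cleavage; the oxygen at C19 is two carbons away from the future carbanion, so it cannot eliminate.

Step 5
Reactants: 6 (S)-glycidol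
Product: 7 (R)-2-[(4-methoxybenzyloxy)methyl]oxirane
Conditions: NaH, 4-MeOC6H4CH2Cl, Bu4NI (cat.), THF, 0 °C to rt
Reagents that add atoms: 4-methoxybenzyl chloride, `COc1ccc(CCl)cc1`
Why: Williamson etherification; the epoxide stereocentre (future C7) is untouched and only its descriptor changes.

Step 6
Reactants: 8 1,3-dithiane
Product: 9 2-(triethylsilyl)-1,3-dithiane
Conditions: n-BuLi, THF, −30 °C; Et3SiCl, −78 °C to rt
Reagents that add atoms: chlorotriethylsilane, `CC[Si](Cl)(CC)CC`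
Why: Corey–Seebach lithiation of 1,3-dithiane at C2 and C-silylation of the anion give the linchpin whose silyl group later ends up as an acid-labile TES ether.

Step 7
Reactants: 9 2-(triethylsilyl)-1,3-dithiane; 7 PMB glycidyl ether; 10 (S)-epichlorohydrin
Product: 13 C6–C12 epoxide, via lithium alkoxide adduct 11 (not isolated), via chlorohydrin alkoxide 12 (not isolated)
Conditions: t-BuLi, Et2O, −78 to −45 °C; 7, −78 to −25 °C; then 10, THF/HMPA, −78 °C to rt
Reagents that add atoms: none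
Why: Three-component dithiane linchpin coupling (anion relay): the lithiated dithiane opens 7 at CH2 in Et2O, where the C-silyl alkoxide persists; HMPA then triggers a 1,4-Brook shift of TES to O7, the new dithiane anion opens 10 at its epoxide CH2 and the alkoxide displaces chloride; C7 and C11 come unchanged from the purchased epoxides.

Step 8
Reactants: 9 2-(triethylsilyl)-1,3-dithiane; 13 C6–C12 epoxide; 10 (S)-epichlorohydrin
Product: 16 C6–C16 epoxide, via lithium alkoxide adduct 14 (not isolated), via chlorohydrin alkoxide 15 (not isolated)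
Conditions: t-BuLi, Et2O, −78 to −45 °C; 13, −78 to −25 °C; then 10, THF/HMPA, −78 °C to rt
Reagents that add atoms: none
Why: The same anion-relay linchpin coupling adds the C13 dithiane, the O11 TES ether and the C15–C16 epoxide; C15 comes from (S)-epichlorohydrin.

Step 9
Reactants: 5 bis-TBS dithiane; 16 C6–C16 epoxide
Product: 17 C6–C20 tris-dithiane alcohol
Conditions: t-BuLi, THF/HMPA (9:1), −78 °C; 16, −78 to −20 °C; then H2O
Reagents that add atoms: none
Why: Corey–Seebach dithiane anion alkylation at the terminal epoxide carbon C16; no stereocentre is formed and C18 cannot epimerise next to a dithiane.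

Step 10
Reactants: 17 tris-dithiane alcohol
Product: 18 C6–C20 9,13,17-triketone
Conditions: Hg(ClO4)2, CaCO3, THF/H2O (5:1), 0 °C
Reagents that add atoms: water, `O`
Why: Mercury-assisted dithiane hydrolysis (Corey–Seebach unmasking), buffered so that the silyl ethers, the PMB ether and the C18 α-stereocentre survive.

Step 11
Reactants: 18 triketone
Product: 19 C6–C20 7,11,15-trihydroxy triketone
Conditions: pyridinium p-toluenesulfonate (0.2 equiv), MeOH/CH2Cl2 (1:3), 0 °C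
Reagents that add atoms: none
Why: Acid-catalysed methanolysis cleaves secondary TES ethers far faster than TBS ethers, so the C7 and C11 hydroxyls needed to direct the reductions are freed while the C19/C20 TBS ethers and the PMB ether stay; the reaction is stopped as soon as the TES ethers are gone to spare the primary C20 silyl ether.

Step 12
Reactants: 19 trihydroxy triketone
Product: 20 C6–C20 hexaol
Conditions: Me4NBH(OAc)3, MeCN/AcOH (1:1), −30 to −20 °C
Reagents that add atoms: none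
Why: Evans–Saksena hydroxyl-directed reduction (internal hydride delivery from an alkoxyacetoxyborohydride); the C9 and C13 ketones are each flanked by two mutually syn β-hydroxyls that direct to the same face and the C17 ketone is directed by the C15 hydroxyl, which sets C9, C13 and C17 1,3-anti to their neighbours and gives 17,18-anti; the silylated C19/C20 oxygens cannot form a hemiketal with the C17 ketone.

Step 13
Reactants: 20 hexaol
Product: 21 octakis-TBS ether
Conditions: TBSOTf (8 equiv), 2,6-lutidine, CH2Cl2, −78 °C to rt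
Reagents that add atoms: tert-butyldimethylsilyl trifluoromethanesulfonate, `CC(C)(C)[Si](C)(C)OS(=O)(=O)C(F)(F)F`
Why: Exhaustive silylation of the six free secondary hydroxyls with the most reactive silylating agent gives one uniform protecting group for the final deprotection.

Step 14
Reactants: 21 octakis-TBS ether
Product: 22 C20 primary alcohol
Conditions: HF·pyridine, pyridine, THF, 0 °C
Reagents that add atoms: none
Why: Selective desilylation; the single primary silyl ether is cleaved much faster than the seven hindered secondary ones.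

Step 15
Reactants: 22 C20 primary alcohol
Product: 23 C20 aldehyde
Conditions: Dess–Martin periodinane, pyridine, CH2Cl2, 0 °C to rt
Reagents that add atoms: none
Why: Dess–Martin oxidation under buffered conditions gives the α-silyloxy aldehyde without epimerising C19.

Step 16
Reactants: 23 C20 aldehyde
Product: 24 fragment A (C6–C21 alkyne)
Conditions: MeC(O)C(N2)P(O)(OMe)2, K2CO3, MeOH, 0 °C to rt
Reagents that add atoms: dimethyl (1-diazo-2-oxopropyl)phosphonate, `CC(=O)C(=[N+]=[N-])P(=O)(OC)OC`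
Why: Ohira–Bestmann (Seyferth–Gilbert) homologation adds C21 and gives the terminal alkyne under conditions mild enough for the α-OTBS centre.

Step 17
Reactants: 25 1-bromo-5-chloropentane; 26 (R)-epichlorohydrin
Product: 29 (R)-2-(6-chlorohexyl)oxirane, via Grignard reagent 27 (not isolated), via chlorohydrin 28 (not isolated)
Conditions: Mg, THF, 35 °C; CuI (5 mol %), 26, −40 to 0 °C; then NaOH (aq.), rt
Reagents that add atoms: none
Why: Copper-catalysed Grignard opening of the epoxide at CH2, then Williamson closure of the chlorohydrin; C31 comes unchanged from (R)-epichlorohydrin.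

Step 18
Reactants: 30 2-(tert-butyldimethylsilyl)-1,3-dithiane; 29 chloro epoxide; 26 (R)-epichlorohydrin
Product: 33 C26–C37 epoxide, via lithium alkoxide adduct 31 (not isolated), via chlorohydrin alkoxide 32 (not isolated)
Conditions: t-BuLi, Et2O, −78 to −45 °C; 29, −78 to −25 °C; then 26, THF/HMPA, −78 °C to rt
Reagents that add atoms: none
Why: Anion-relay dithiane linchpin coupling as in step 7, here with the TBS linchpin so that the O31 silyl ether lasts to the end; the epoxide reacts faster than the primary chloride at low temperature, and C27 comes from (R)-epichlorohydrin.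

Step 19
Reactants: 30 2-(tert-butyldimethylsilyl)-1,3-dithiane; 33 C26–C37 epoxide; 34 (R)-benzyl glycidyl ether
Product: 36 C22–C37 bis-dithiane alcohol, via lithium alkoxide adduct 35 (not isolated)
Conditions: t-BuLi, Et2O, −78 to −45 °C; 33, −78 to −25 °C; then 34, THF/HMPA, −78 to 0 °C; then H2O
Reagents that add atoms: none
Why: Anion-relay linchpin coupling ending with an epoxide that leaves a free C23 hydroxyl; C23 comes from the purchased glycidyl ether.

Step 20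
Reactants: 36 bis-dithiane alcohol
Product: 37 C22–C37 22,23-diol
Conditions: Raney Ni (W-2), H2 (1 atm), EtOH, 60 °C
Reagents that add atoms: none
Why: Mozingo hydrogenolytic desulfurisation turns both dithianes into CH2 (the 1,5-diol spacing) and cleaves the benzyl ether while no unsaturation is present; the primary chloride is inert.

Step 21
Reactants: 37 22,23-diol
Product: 39 fragment B (C22–C37 epoxide), via primary tosylate 38 (not isolated)
Conditions: NaH, THF, 0 °C; 1-(p-toluenesulfonyl)imidazole, 0 °C to rt; then H2O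
Reagents that add atoms: none
Why: One-pot selective primary sulfonylation and Williamson closure gives the terminal epoxide with retention at C23.

Step 22
Reactants: 40 1-bromo-4-chlorobutane; 41 (R)-propylene oxide
Product: 43 (R)-7-chloroheptan-2-ol, via Grignard reagent 42 (not isolated)
Conditions: Mg, THF, 35 °C; CuI (5 mol %), 41, −30 to 0 °C; then H2O
Reagents that add atoms: none
Why: Copper-catalysed Grignard opening of the epoxide at CH2; C49 comes unchanged from (R)-propylene oxide.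

Step 23
Reactants: 43 (R)-7-chloroheptan-2-ol
Product: 44 (R)-tert-butyl[(7-chloroheptan-2-yl)oxy]dimethylsilane
Conditions: TBSCl, imidazole, DMF, rt
Reagents that add atoms: tert-butyldimethylsilyl chloride, `CC(C)(C)[Si](C)(C)Cl`
Why: Standard silyl ether formation before Grignard generation.

Step 24
Reactants: 45 (R)-3-hydroxy-γ-butyrolactone
Product: 46 (3R,4R)-4-hydroxy-3-methyloxolan-2-one
Conditions: LiN(i-Pr)2 (2.2 equiv), THF, −78 to −40 °C; MeI, −78 to −30 °C; then H2O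
Reagents that add atoms: iodomethane, `CI`
Why: Fráter–Seebach-type dianion alkylation trans to the C41 alkoxide sets C42 (41,42-syn in the open chain) under substrate control.

Step 25
Reactants: 46 (3R,4R)-4-hydroxy-3-methyloxolan-2-one
Product: 47 methyl (2R)-2-[(4R)-2,2-dimethyl-1,3-dioxolan-4-yl]propanoate
Conditions: Me2C(OMe)2, MeOH, p-TsOH (5 mol %), rt
Reagents that add atoms: 2,2-dimethoxypropane, `COC(C)(C)OC`; methanol, `CO`
Why: Acid-catalysed lactone methanolysis with trapping of the C40/C41 diol as the five-membered acetonide (transketalisation) drives the ring opening; no stereocentre is touched.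

Step 26
Reactants: 47 acetonide ester; 44 silyl ether chloride
Product: 50 C40–C50 ketone, via Grignard reagent 48 (not isolated), via Weinreb amide 49 (not isolated)
Conditions: 44, Mg, THF, 60 °C; separately 47, MeNH(OMe)·HCl, i-PrMgCl, THF, −20 °C; then the Grignard solution, −20 to 0 °C; then H2O
Reagents that add atoms: none
Why: One-pot Weinreb amide formation and Grignard acylation; the chelated tetrahedral intermediate prevents over-addition and the low temperature keeps C42 intact.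

Step 27
Reactants: 50 C40–C50 ketone
Product: 51 C40–C50 43-alcohol
Conditions: Zn(BH4)2, Et2O, −30 °C; then H2O
Reagents that add atoms: none
Why: Chelation-controlled (Cram-chelate) reduction: zinc bridges the C43 carbonyl and O41, and hydride attacks the face opposite the C42 methyl and the C40 arm, which sets C43 42,43-syn and 41,43-syn.

Step 28
Reactants: 51 43-alcohol
Product: 52 43,49-bis-TBS ether
Conditions: TBSOTf, 2,6-lutidine, CH2Cl2, −78 °C
Reagents that add atoms: tert-butyldimethylsilyl trifluoromethanesulfonate, `CC(C)(C)[Si](C)(C)OS(=O)(=O)C(F)(F)F`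
Why: Low-temperature silylation protects the C43 hydroxyl and leaves the acetonide intact.

Step 29
Reactants: 52 bis-TBS ether
Product: 53 C40–C50 40,41-diol
Conditions: CuCl2·2H2O, MeCN, 0 °C
Reagents that add atoms: none
Why: Mild Lewis-acid hydrolysis removes the terminal acetonide selectively in the presence of secondary silyl ethers.

Step 30
Reactants: 53 40,41-diol
Product: 55 fragment C (C40–C50 epoxide), via primary tosylate 54 (not isolated)
Conditions: NaH, THF, 0 °C; 1-(p-toluenesulfonyl)imidazole, 0 °C to rt; then H2O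
Reagents that add atoms: none
Why: Selective primary sulfonylation and Williamson closure gives the C40–C41 epoxide with retention at C41.

Step 31
Reactants: 56 5-bromo-2H-pyran-2-one
Product: 57 5-methyl-2H-pyran-2-one
Conditions: MeZnCl, Pd(PPh3)4 (5 mol %), THF, rt
Reagents that add atoms: methylzinc chloride, `C[Zn]Cl`
Why: Negishi cross-coupling at the vinylic C–Br bond (insertion of zerovalent palladium); the non-basic zinc reagent spares the lactone.

Step 32
Reactants: 24 fragment A; 39 fragment B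
Product: 58 C6–C37 alkynol
Conditions: n-BuLi, THF, −78 °C; BF3·OEt2; 39, −78 °C; then H2O
Reagents that add atoms: none
Why: Yamaguchi alkynylation (BF3-promoted opening of the epoxide by the lithium acetylide at C22) forms C21–C22 and leaves C23 untouched.

Step 33
Reactants: 58 alkynol
Product: 59 23-O-TBS ether
Conditions: TBSOTf, 2,6-lutidine, CH2Cl2, −78 to 0 °C
Reagents that add atoms: tert-butyldimethylsilyl trifluoromethanesulfonate, `CC(C)(C)[Si](C)(C)OS(=O)(=O)C(F)(F)F`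
Why: Silylation of the new hydroxyl keeps C41–OH as the only free hydroxyl later on.

Step 34
Reactants: 59 chloride
Product: 60 C6–C39 diyne
Conditions: LiC≡CH·H2N(CH2)2NH2, NaI (10 mol %), DMSO/THF, rt
Reagents that add atoms: lithium acetylide (ethylenediamine complex), `[Li+].[C-]#C`
Why: SN2 alkylation of lithium acetylide by the unhindered primary chloride (iodide-assisted) adds C38–C39 as a terminal alkyne.

Step 35
Reactants: 60 diyne; 55 fragment C
Product: 61 C6–C50 diynol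
Conditions: n-BuLi, THF, −78 °C; BF3·OEt2; 55, −78 °C; then H2O
Reagents that add atoms: none
Why: Yamaguchi alkynylation at C40 forms C39–C40 and releases C41–OH as the only free hydroxyl of the chain.

Step 36
Reactants: 61 diynol
Product: 62 (20Z,38Z)-dienol
Conditions: H2 (1 atm), Pd/CaCO3 poisoned with Pb(OAc)2, quinoline, EtOAc, rt
Reagents that add atoms: none
Why: Lindlar semi-hydrogenation adds H2 syn to both alkynes and gives the 20Z and 38Z alkenes.

Step 37
Reactants: 62 dienol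
Product: 63 6,41-diol
Conditions: DDQ, CH2Cl2/pH 7 buffer (10:1), 0 °C
Reagents that add atoms: none
Why: Oxidative cleavage of the PMB ether frees the primary C6 hydroxyl without touching silyl ethers or alkenes.

Step 38
Reactants: 63 6,41-diol
Product: 64 C6 bromide
Conditions: CBr4, PPh3, CH2Cl2, 0 °C
Reagents that add atoms: carbon tetrabromide, `BrC(Br)(Br)Br`
Why: Appel bromination is selective for the primary hydroxyl; the hindered secondary C41 hydroxyl does not react at 0 °C.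

Step 39
Reactants: 64 C6 bromide; 57 5-methyl-2H-pyran-2-one
Product: 65 seco acid
Conditions: 57 (3 equiv), NiBr2·MeOCH2CH2OMe (10 mol %), 4,4'-di-tert-butyl-2,2'-bipyridine (12 mol %), Ir[dF(CF3)ppy]2(dtbbpy)PF6 (2 mol %), (Me3Si)3SiH, Na2CO3, MeOCH2CH2OMe, 450 nm LEDs, 25 °C; then pH 4 buffer
Reagents that add atoms: none
Why: Proposed new method: bipyridine-ligated zerovalent nickel is expected to bind C5=C6 of pyranone 57 and insert into its vinylic C–O bond, giving a seven-membered nickelacycle in which the carboxylate stays bound through oxygen and both ring double bonds keep their cis geometry; the primary C6 radical, released from 64 by bromine-atom abstraction with the photochemically generated (Me3Si)3Si radical, is captured at nickel, and the trivalent alkyl(dienyl)nickel carboxylate reductively eliminates with retention to form C5–C6, so the ring geometry becomes the (2Z,4Z)-dienoic acid and the acid for ring closure is released in the same step, while the photocatalyst returns monovalent nickel to the zerovalent state; the closest known reaction types are the silyl-radical-mediated nickel/photoredox cross-electrophile coupling of alkyl bromides with alkenyl or aryl halides and nickel-catalysed couplings of enol esters by C(sp2)–O insertion, neither shown for a 2-pyranone C–O bond.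

Step 40
Reactants: 65 seco acid
Product: 67 dodecakis-TBS macrolactone, via mixed anhydride 66 (not isolated)
Conditions: 2,4,6-Cl3C6H2COCl, Et3N, THF, rt; then slow addition to DMAP, toluene (1 mM), 40 °C
Reagents that add atoms: none
Why: Yamaguchi macrolactonisation; C41–OH is the only free hydroxyl, and high dilution favours closure of the 42-membered ring with retention at C41.

Step 41
Reactants: 67 dodecakis-TBS macrolactone
Product: 68 CNP0071908.2
Conditions: HF·pyridine, pyridine, THF, 0 °C to rt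
Reagents that add atoms: none
Why: Buffered fluoride-mediated global desilylation removes all twelve silyl ethers and is mild enough for the (2Z,4Z)-dienoate lactone and the allylic C19 carbinol.

**Compound list**

1 | (S)-3-hydroxy-γ-butyrolactone [(4S)-4-hydroxyoxolan-2-one] | `O=C1C[C@H](O)CO1` | starting material
2 | (3S,4S)-4-hydroxy-3-methyloxolan-2-one (trans; C17–C20 with the C18 methyl) | `O=C1[C@@H](C)[C@H](O)CO1` | intermediate
3 | (3S,4S)-3-methyloxolane-2,4-diol (lactol, anomer mixture) | `OC1[C@@H](C)[C@H](O)CO1` | intermediate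
4 | (2S,3S)-3-(1,3-dithian-2-yl)butane-1,2-diol | `S1CCCSC1[C@@H](C)[C@H](O)CO` | intermediate
5 | 2-[(2S,3S)-3,4-bis(tert-butyldimethylsilyloxy)butan-2-yl]-1,3-dithiane (C17–C20) | `S1CCCSC1[C@@H](C)[C@H](O[Si](C)(C)C(C)(C)C)CO[Si](C)(C)C(C)(C)C` | intermediate
6 | (S)-glycidol | `OC[C@H]1CO1` | starting material
7 | (R)-2-[(4-methoxybenzyloxy)methyl]oxirane (C6–C8) | `COc1ccc(COC[C@H]2CO2)cc1` | intermediate
8 | 1,3-dithiane | `C1CSCSC1` | starting material
9 | 2-(triethylsilyl)-1,3-dithiane | `CC[Si](CC)(CC)C1SCCCS1` | intermediate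
10 | (S)-epichlorohydrin | `ClC[C@@H]1CO1` | starting material
11 | lithium alkoxide from lithiated 9 and 7 (6-OPMB; O7–Li; TES still on the C9 dithiane) | `COc1ccc(COC[C@H]([O-])CC2(SCCCS2)[Si](CC)(CC)CC)cc1.[Li+]` | intermediate
12 | lithium chlorohydrin alkoxide (6-OPMB; 7-OTES; C9 dithiane; O11–Li; 12-Cl) | `COc1ccc(COC[C@H](O[Si](CC)(CC)CC)CC2(SCCCS2)C[C@H]([O-])CCl)cc1.[Li+]` | intermediate
13 | C6–C12 epoxide (6-OPMB; 7-OTES; C9 1,3-dithiane; C11–C12 oxirane) | `COc1ccc(COC[C@H](O[Si](CC)(CC)CC)CC2(SCCCS2)C[C@H]3CO3)cc1` | intermediate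
14 | lithium alkoxide from lithiated 9 and 13 (O11–Li; TES still on the C13 dithiane) | `COc1ccc(COC[C@H](O[Si](CC)(CC)CC)CC2(SCCCS2)C[C@H]([O-])CC3(SCCCS3)[Si](CC)(CC)CC)cc1.[Li+]` | intermediate
15 | lithium chlorohydrin alkoxide (7,11-bis-OTES; C9/C13 dithianes; O15–Li; 16-Cl) | `COc1ccc(COC[C@H](O[Si](CC)(CC)CC)CC2(SCCCS2)C[C@H](O[Si](CC)(CC)CC)CC3(SCCCS3)C[C@H]([O-])CCl)cc1.[Li+]` | intermediate
16 | C6–C16 epoxide (6-OPMB; 7,11-bis-OTES; C9/C13 dithianes; C15–C16 oxirane) | `COc1ccc(COC[C@H](O[Si](CC)(CC)CC)CC2(SCCCS2)C[C@H](O[Si](CC)(CC)CC)CC3(SCCCS3)C[C@H]4CO4)cc1` | intermediate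
17 | C6–C20 tris-dithiane alcohol (6-OPMB; 7,11-bis-OTES; 19,20-bis-OTBS; C9/C13/C17 dithianes; free 15-OH; 18-methyl) | `COc1ccc(COC[C@H](O[Si](CC)(CC)CC)CC2(SCCCS2)C[C@H](O[Si](CC)(CC)CC)CC3(SCCCS3)C[C@H](O)CC4(SCCCS4)[C@@H](C)[C@H](O[Si](C)(C)C(C)(C)C)CO[Si](C)(C)C(C)(C)C)cc1` | intermediate
18 | C6–C20 9,13,17-triketone (6-OPMB; 7,11-bis-OTES; 19,20-bis-OTBS; free 15-OH) | `COc1ccc(COC[C@H](O[Si](CC)(CC)CC)CC(=O)C[C@H](O[Si](CC)(CC)CC)CC(=O)C[C@H](O)CC(=O)[C@@H](C)[C@H](O[Si](C)(C)C(C)(C)C)CO[Si](C)(C)C(C)(C)C)cc1` | intermediate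
19 | C6–C20 7,11,15-trihydroxy-9,13,17-triketone (6-OPMB; 19,20-bis-OTBS) | `COc1ccc(COC[C@H](O)CC(=O)C[C@H](O)CC(=O)C[C@H](O)CC(=O)[C@@H](C)[C@H](O[Si](C)(C)C(C)(C)C)CO[Si](C)(C)C(C)(C)C)cc1` | intermediate
20 | C6–C20 7,9,11,13,15,17-hexaol (6-OPMB; 19,20-bis-OTBS; 18-methyl; all 1,3-anti from C7 to C17) | `COc1ccc(COC[C@H](O)C[C@@H](O)C[C@H](O)C[C@@H](O)C[C@H](O)C[C@@H](O)[C@@H](C)[C@H](O[Si](C)(C)C(C)(C)C)CO[Si](C)(C)C(C)(C)C)cc1` | intermediate
21 | octakis-TBS ether (6-OPMB; TBS ethers at O7, O9, O11, O13, O15, O17, O19, O20) | `COc1ccc(COC[C@H](O[Si](C)(C)C(C)(C)C)C[C@@H](O[Si](C)(C)C(C)(C)C)C[C@H](O[Si](C)(C)C(C)(C)C)C[C@@H](O[Si](C)(C)C(C)(C)C)C[C@H](O[Si](C)(C)C(C)(C)C)C[C@@H](O[Si](C)(C)C(C)(C)C)[C@@H](C)[C@H](O[Si](C)(C)C(C)(C)C)CO[Si](C)(C)C(C)(C)C)cc1` | intermediate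
22 | C20 primary alcohol (6-OPMB; TBS ethers at O7, O9, O11, O13, O15, O17, O19) | `COc1ccc(COC[C@H](O[Si](C)(C)C(C)(C)C)C[C@@H](O[Si](C)(C)C(C)(C)C)C[C@H](O[Si](C)(C)C(C)(C)C)C[C@@H](O[Si](C)(C)C(C)(C)C)C[C@H](O[Si](C)(C)C(C)(C)C)C[C@@H](O[Si](C)(C)C(C)(C)C)[C@@H](C)[C@H](O[Si](C)(C)C(C)(C)C)CO)cc1` | intermediate
23 | C20 aldehyde (otherwise as 22) | `COc1ccc(COC[C@H](O[Si](C)(C)C(C)(C)C)C[C@@H](O[Si](C)(C)C(C)(C)C)C[C@H](O[Si](C)(C)C(C)(C)C)C[C@@H](O[Si](C)(C)C(C)(C)C)C[C@H](O[Si](C)(C)C(C)(C)C)C[C@@H](O[Si](C)(C)C(C)(C)C)[C@@H](C)[C@H](O[Si](C)(C)C(C)(C)C)C=O)cc1` | intermediate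
24 | fragment A: C6–C21 alkyne (6-OPMB; seven TBS ethers at O7–O19; terminal C20≡C21) | `COc1ccc(COC[C@H](O[Si](C)(C)C(C)(C)C)C[C@@H](O[Si](C)(C)C(C)(C)C)C[C@H](O[Si](C)(C)C(C)(C)C)C[C@@H](O[Si](C)(C)C(C)(C)C)C[C@H](O[Si](C)(C)C(C)(C)C)C[C@@H](O[Si](C)(C)C(C)(C)C)[C@@H](C)[C@H](O[Si](C)(C)C(C)(C)C)C#C)cc1` | intermediate
25 | 1-bromo-5-chloropentane | `ClCCCCCBr` | starting material
26 | (R)-epichlorohydrin | `ClC[C@H]1CO1` | starting material
27 | 5-chloropentylmagnesium bromide | `ClCCCCC[Mg]Br` | intermediate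
28 | (R)-1,8-dichlorooctan-2-ol (formed as its magnesium alkoxide) | `ClCCCCCC[C@@H](O)CCl` | intermediate
29 | (R)-2-(6-chlorohexyl)oxirane (C30–C37) | `ClCCCCCC[C@@H]1CO1` | intermediate
30 | 2-(tert-butyldimethylsilyl)-1,3-dithiane | `CC(C)(C)[Si](C)(C)C1SCCCS1` | starting material
31 | lithium alkoxide from lithiated 30 and 29 (O31–Li; TBS still on the C29 dithiane) | `CC(C)(C)[Si](C)(C)C1(SCCCS1)C[C@H]([O-])CCCCCCCl.[Li+]` | intermediate
32 | lithium chlorohydrin alkoxide (26-Cl; O27–Li; C29 dithiane; 31-OTBS; 37-Cl) | `ClC[C@H]([O-])CC1(SCCCS1)C[C@H](O[Si](C)(C)C(C)(C)C)CCCCCCCl.[Li+]` | intermediate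
33 | C26–C37 epoxide (C26–C27 oxirane; C29 dithiane; 31-OTBS; 37-Cl) | `C1[C@H](O1)CC2(SCCCS2)C[C@H](O[Si](C)(C)C(C)(C)C)CCCCCCCl` | intermediate
34 | (R)-benzyl glycidyl ether | `c1ccccc1COC[C@H]1CO1` | starting material
35 | lithium alkoxide from lithiated 30 and 33 (O27–Li; TBS still on the C25 dithiane) | `CC(C)(C)[Si](C)(C)C1(SCCCS1)C[C@H]([O-])CC2(SCCCS2)C[C@H](O[Si](C)(C)C(C)(C)C)CCCCCCCl.[Li+]` | intermediate
36 | C22–C37 bis-dithiane alcohol (22-OBn; free 23-OH; C25/C29 dithianes; 27,31-bis-OTBS; 37-Cl) | `c1ccccc1COC[C@H](O)CC2(SCCCS2)C[C@H](O[Si](C)(C)C(C)(C)C)CC3(SCCCS3)C[C@H](O[Si](C)(C)C(C)(C)C)CCCCCCCl` | intermediate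
37 | C22–C37 22,23-diol (27,31-bis-OTBS; 37-Cl) | `OC[C@H](O)CCC[C@H](O[Si](C)(C)C(C)(C)C)CCC[C@H](O[Si](C)(C)C(C)(C)C)CCCCCCCl` | intermediate
38 | C22 primary tosylate of 37 | `Cc1ccc(cc1)S(=O)(=O)OC[C@H](O)CCC[C@H](O[Si](C)(C)C(C)(C)C)CCC[C@H](O[Si](C)(C)C(C)(C)C)CCCCCCCl` | intermediate
39 | fragment B: C22–C37 epoxide (C22–C23 oxirane; 27,31-bis-OTBS; 37-Cl) | `C1[C@H](O1)CCC[C@H](O[Si](C)(C)C(C)(C)C)CCC[C@H](O[Si](C)(C)C(C)(C)C)CCCCCCCl` | intermediate
40 | 1-bromo-4-chlorobutane | `ClCCCCBr` | starting material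
41 | (R)-propylene oxide | `C[C@@H]1CO1` | starting material
42 | 4-chlorobutylmagnesium bromide | `ClCCCC[Mg]Br` | intermediate
43 | (R)-7-chloroheptan-2-ol (C44–C50) | `ClCCCCC[C@@H](C)O` | intermediate
44 | (R)-tert-butyl[(7-chloroheptan-2-yl)oxy]dimethylsilane | `ClCCCCC[C@@H](C)O[Si](C)(C)C(C)(C)C` | intermediate
45 | (R)-3-hydroxy-γ-butyrolactone [(4R)-4-hydroxyoxolan-2-one] | `O=C1C[C@@H](O)CO1` | starting material
46 | (3R,4R)-4-hydroxy-3-methyloxolan-2-one (trans; C40–C43 with the C42 methyl) | `O=C1[C@H](C)[C@@H](O)CO1` | intermediate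
47 | methyl (2R)-2-[(4R)-2,2-dimethyl-1,3-dioxolan-4-yl]propanoate | `COC(=O)[C@H](C)[C@@H]1COC(C)(C)O1` | intermediate
48 | [(6R)-6-(tert-butyldimethylsilyloxy)heptyl]magnesium chloride | `Cl[Mg]CCCCC[C@@H](C)O[Si](C)(C)C(C)(C)C` | intermediate
49 | (2R)-N-methoxy-N-methyl-2-[(4R)-2,2-dimethyl-1,3-dioxolan-4-yl]propanamide | `CON(C)C(=O)[C@H](C)[C@@H]1COC(C)(C)O1` | intermediate
50 | C40–C50 ketone (40,41-acetonide; 42-methyl; 43-oxo; 49-OTBS) | `C1OC(C)(C)O[C@@H]1[C@@H](C)C(=O)CCCCC[C@@H](C)O[Si](C)(C)C(C)(C)C` | intermediate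
51 | C40–C50 43-alcohol (41,42-syn; 42,43-syn; 40,41-acetonide; 49-OTBS) | `C1OC(C)(C)O[C@@H]1[C@@H](C)[C@H](O)CCCCC[C@@H](C)O[Si](C)(C)C(C)(C)C` | intermediate
52 | 43,49-bis-TBS ether of 51 | `C1OC(C)(C)O[C@@H]1[C@@H](C)[C@H](O[Si](C)(C)C(C)(C)C)CCCCC[C@@H](C)O[Si](C)(C)C(C)(C)C` | intermediate
53 | C40–C50 40,41-diol (43,49-bis-OTBS) | `OC[C@H](O)[C@@H](C)[C@H](O[Si](C)(C)C(C)(C)C)CCCCC[C@@H](C)O[Si](C)(C)C(C)(C)C` | intermediate
54 | C40 primary tosylate of 53 | `Cc1ccc(cc1)S(=O)(=O)OC[C@H](O)[C@@H](C)[C@H](O[Si](C)(C)C(C)(C)C)CCCCC[C@@H](C)O[Si](C)(C)C(C)(C)C` | intermediate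
55 | fragment C: C40–C50 epoxide (C40–C41 oxirane; 42-methyl; 43,49-bis-OTBS) | `C1O[C@@H]1[C@@H](C)[C@H](O[Si](C)(C)C(C)(C)C)CCCCC[C@@H](C)O[Si](C)(C)C(C)(C)C` | intermediate
56 | 5-bromo-2H-pyran-2-one | `BrC1=COC(=O)C=C1` | starting material
57 | 5-methyl-2H-pyran-2-one (C1–C5 with the C4 methyl) | `CC1=COC(=O)C=C1` | intermediate
58 | C6–C37 alkynol (6-OPMB; seven TBS at O7–O19; C20≡C21; free 23-OH; 27,31-bis-OTBS; 37-Cl) | `COc1ccc(COC[C@H](O[Si](C)(C)C(C)(C)C)C[C@@H](O[Si](C)(C)C(C)(C)C)C[C@H](O[Si](C)(C)C(C)(C)C)C[C@@H](O[Si](C)(C)C(C)(C)C)C[C@H](O[Si](C)(C)C(C)(C)C)C[C@@H](O[Si](C)(C)C(C)(C)C)[C@@H](C)[C@H](O[Si](C)(C)C(C)(C)C)C#CC[C@H](O)CCC[C@H](O[Si](C)(C)C(C)(C)C)CCC[C@H](O[Si](C)(C)C(C)(C)C)CCCCCCCl)cc1` | intermediate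
59 | 23-O-TBS ether of 58 | `COc1ccc(COC[C@H](O[Si](C)(C)C(C)(C)C)C[C@@H](O[Si](C)(C)C(C)(C)C)C[C@H](O[Si](C)(C)C(C)(C)C)C[C@@H](O[Si](C)(C)C(C)(C)C)C[C@H](O[Si](C)(C)C(C)(C)C)C[C@@H](O[Si](C)(C)C(C)(C)C)[C@@H](C)[C@H](O[Si](C)(C)C(C)(C)C)C#CC[C@H](O[Si](C)(C)C(C)(C)C)CCC[C@H](O[Si](C)(C)C(C)(C)C)CCC[C@H](O[Si](C)(C)C(C)(C)C)CCCCCCCl)cc1` | intermediate
60 | C6–C39 diyne (as 59 with C37–C38≡C39–H in place of 37-Cl) | `COc1ccc(COC[C@H](O[Si](C)(C)C(C)(C)C)C[C@@H](O[Si](C)(C)C(C)(C)C)C[C@H](O[Si](C)(C)C(C)(C)C)C[C@@H](O[Si](C)(C)C(C)(C)C)C[C@H](O[Si](C)(C)C(C)(C)C)C[C@@H](O[Si](C)(C)C(C)(C)C)[C@@H](C)[C@H](O[Si](C)(C)C(C)(C)C)C#CC[C@H](O[Si](C)(C)C(C)(C)C)CCC[C@H](O[Si](C)(C)C(C)(C)C)CCC[C@H](O[Si](C)(C)C(C)(C)C)CCCCCCC#C)cc1` | intermediate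
61 | C6–C50 diynol (6-OPMB; twelve TBS ethers; C20≡C21 and C38≡C39; free 41-OH) | `COc1ccc(COC[C@H](O[Si](C)(C)C(C)(C)C)C[C@@H](O[Si](C)(C)C(C)(C)C)C[C@H](O[Si](C)(C)C(C)(C)C)C[C@@H](O[Si](C)(C)C(C)(C)C)C[C@H](O[Si](C)(C)C(C)(C)C)C[C@@H](O[Si](C)(C)C(C)(C)C)[C@@H](C)[C@H](O[Si](C)(C)C(C)(C)C)C#CC[C@H](O[Si](C)(C)C(C)(C)C)CCC[C@H](O[Si](C)(C)C(C)(C)C)CCC[C@H](O[Si](C)(C)C(C)(C)C)CCCCCCC#CC[C@@H]([C@@H](C)[C@H](O[Si](C)(C)C(C)(C)C)CCCCC[C@@H](C)O[Si](C)(C)C(C)(C)C)O)cc1` | intermediate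
62 | C6–C50 (20Z,38Z)-dienol (6-OPMB; twelve TBS ethers; free 41-OH) | `COc1ccc(COC[C@H](O[Si](C)(C)C(C)(C)C)C[C@@H](O[Si](C)(C)C(C)(C)C)C[C@H](O[Si](C)(C)C(C)(C)C)C[C@@H](O[Si](C)(C)C(C)(C)C)C[C@H](O[Si](C)(C)C(C)(C)C)C[C@@H](O[Si](C)(C)C(C)(C)C)[C@@H](C)[C@H](O[Si](C)(C)C(C)(C)C)/C=C\C[C@H](O[Si](C)(C)C(C)(C)C)CCC[C@H](O[Si](C)(C)C(C)(C)C)CCC[C@H](O[Si](C)(C)C(C)(C)C)CCCCCC/C=C\C[C@@H]([C@@H](C)[C@H](O[Si](C)(C)C(C)(C)C)CCCCC[C@@H](C)O[Si](C)(C)C(C)(C)C)O)cc1` | intermediate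
63 | C6–C50 6,41-diol (twelve TBS ethers; 20Z,38Z) | `OC[C@H](O[Si](C)(C)C(C)(C)C)C[C@@H](O[Si](C)(C)C(C)(C)C)C[C@H](O[Si](C)(C)C(C)(C)C)C[C@@H](O[Si](C)(C)C(C)(C)C)C[C@H](O[Si](C)(C)C(C)(C)C)C[C@@H](O[Si](C)(C)C(C)(C)C)[C@@H](C)[C@H](O[Si](C)(C)C(C)(C)C)/C=C\C[C@H](O[Si](C)(C)C(C)(C)C)CCC[C@H](O[Si](C)(C)C(C)(C)C)CCC[C@H](O[Si](C)(C)C(C)(C)C)CCCCCC/C=C\C[C@@H]([C@@H](C)[C@H](O[Si](C)(C)C(C)(C)C)CCCCC[C@@H](C)O[Si](C)(C)C(C)(C)C)O` | intermediate
64 | C6–C50 6-bromide (twelve TBS ethers; 20Z,38Z; free 41-OH) | `BrC[C@H](O[Si](C)(C)C(C)(C)C)C[C@@H](O[Si](C)(C)C(C)(C)C)C[C@H](O[Si](C)(C)C(C)(C)C)C[C@@H](O[Si](C)(C)C(C)(C)C)C[C@H](O[Si](C)(C)C(C)(C)C)C[C@@H](O[Si](C)(C)C(C)(C)C)[C@@H](C)[C@H](O[Si](C)(C)C(C)(C)C)/C=C\C[C@H](O[Si](C)(C)C(C)(C)C)CCC[C@H](O[Si](C)(C)C(C)(C)C)CCC[C@H](O[Si](C)(C)C(C)(C)C)CCCCCC/C=C\C[C@@H]([C@@H](C)[C@H](O[Si](C)(C)C(C)(C)C)CCCCC[C@@H](C)O[Si](C)(C)C(C)(C)C)O` | intermediate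
65 | seco acid (2Z,4Z,20Z,38Z; twelve TBS ethers; free 41-OH) | `OC(=O)/C=C\C(C)=C/C[C@H](O[Si](C)(C)C(C)(C)C)C[C@@H](O[Si](C)(C)C(C)(C)C)C[C@H](O[Si](C)(C)C(C)(C)C)C[C@@H](O[Si](C)(C)C(C)(C)C)C[C@H](O[Si](C)(C)C(C)(C)C)C[C@@H](O[Si](C)(C)C(C)(C)C)[C@@H](C)[C@H](O[Si](C)(C)C(C)(C)C)/C=C\C[C@H](O[Si](C)(C)C(C)(C)C)CCC[C@H](O[Si](C)(C)C(C)(C)C)CCC[C@H](O[Si](C)(C)C(C)(C)C)CCCCCC/C=C\C[C@@H]([C@@H](C)[C@H](O[Si](C)(C)C(C)(C)C)CCCCC[C@@H](C)O[Si](C)(C)C(C)(C)C)O` | intermediate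
66 | mixed anhydride of 65 with 2,4,6-trichlorobenzoic acid | `O=C(OC(=O)/C=C\C(C)=C/C[C@H](O[Si](C)(C)C(C)(C)C)C[C@@H](O[Si](C)(C)C(C)(C)C)C[C@H](O[Si](C)(C)C(C)(C)C)C[C@@H](O[Si](C)(C)C(C)(C)C)C[C@H](O[Si](C)(C)C(C)(C)C)C[C@@H](O[Si](C)(C)C(C)(C)C)[C@@H](C)[C@H](O[Si](C)(C)C(C)(C)C)/C=C\C[C@H](O[Si](C)(C)C(C)(C)C)CCC[C@H](O[Si](C)(C)C(C)(C)C)CCC[C@H](O[Si](C)(C)C(C)(C)C)CCCCCC/C=C\C[C@@H]([C@@H](C)[C@H](O[Si](C)(C)C(C)(C)C)CCCCC[C@@H](C)O[Si](C)(C)C(C)(C)C)O)c1c(Cl)cc(Cl)cc1Cl` | intermediate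
67 | dodecakis-TBS ether of the target macrolactone | `O=C1/C=C\C(C)=C/C[C@H](O[Si](C)(C)C(C)(C)C)C[C@@H](O[Si](C)(C)C(C)(C)C)C[C@H](O[Si](C)(C)C(C)(C)C)C[C@@H](O[Si](C)(C)C(C)(C)C)C[C@H](O[Si](C)(C)C(C)(C)C)C[C@@H](O[Si](C)(C)C(C)(C)C)[C@@H](C)[C@H](O[Si](C)(C)C(C)(C)C)/C=C\C[C@H](O[Si](C)(C)C(C)(C)C)CCC[C@H](O[Si](C)(C)C(C)(C)C)CCC[C@H](O[Si](C)(C)C(C)(C)C)CCCCCC/C=C\C[C@@H]([C@@H](C)[C@H](O[Si](C)(C)C(C)(C)C)CCCCC[C@@H](C)O[Si](C)(C)C(C)(C)C)O1` | intermediate
68 | CNP0071908.2 | `CC1=C/C[C@H](O)C[C@@H](O)C[C@H](O)C[C@@H](O)C[C@H](O)C[C@@H](O)[C@@H](C)[C@H](O)/C=C\C[C@H](O)CCC[C@H](O)CCC[C@H](O)CCCCCC/C=C\C[C@@H]([C@@H](C)[C@H](O)CCCCC[C@@H](C)O)OC(=O)/C=C\1` | target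

**Step count and risks**

Total step count: 41. Longest linear sequence: 22 steps (steps 1–4, 9–16 and 32–41).

The three steps most likely to fail:

1. Step 39 (the proposed nickel/photoredox ring-opening coupling). Nickel may insert into the acyl C–O bond of the pyranone instead of the vinylic one, or the C6 radical may add conjugatively to the pyranone and open the ring to the 4E acid. The fallback uses known chemistry, sets out from 64 and returns at 65. Copper-catalysed anti addition of MeMgBr to propargyl alcohol with an I2 quench gives (Z)-3-iodo-2-methylprop-2-en-1-ol F1. MnO2 oxidation gives (Z)-3-iodo-2-methylprop-2-enal F2. Still–Gennari olefination with (CF3CH2O)2P(O)CH2CO2Me, KN(SiMe3)2 and 18-crown-6 at −78 °C gives methyl (2Z,4Z)-5-iodo-4-methylpenta-2,4-dienoate F3. A thermal nickel-catalysed reductive cross-electrophile coupling of 64 with F3 (NiBr2·MeOCH2CH2OMe, 4,4'-di-tert-butyl-2,2'-bipyridine, Zn, NaI, N,N-dimethylacetamide, 25 °C; alkene geometry is retained) gives the methyl ester of the seco acid F4. Me3SnOH in 1,2-dichloroethane at 70 °C cleaves the ester to 65.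

2. Step 40 (macrolactonisation). DMAP can add reversibly to the activated (2Z)-dienoate and scramble the C2=C3 geometry, and a 42-membered ring competes with oligomers. The fallback sets out from 65 and returns at 67. It replaces base-mediated acyl transfer by an isolable enol ester that closes under acid catalysis: ethoxyacetylene with [RuCl2(p-cymene)]2 (2 mol %) in toluene gives the 1-ethoxyvinyl ester of the seco acid F5, which is filtered through silica and added slowly to camphorsulfonic acid (10 mol %) in toluene (1 mM, 50 °C).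

3. Step 10 (three dithianes hydrolysed at once next to silyl ethers, a free hydroxyl and the C18 α-stereocentre). The fallback sets out from 17 and returns at 19. It unmasks the hydroxyls before the carbonyls and replaces mercury-assisted hydrolysis by an oxidative cleavage. Pyridinium p-toluenesulfonate in MeOH/CH2Cl2 at 0 °C removes the two TES ethers while no ketone is present and gives the C6–C20 tris-dithiane 7,11,15-triol F6. PhI(O2CCF3)2 with NaHCO3 in MeCN/H2O (9:1) at 0 °C then cleaves the three dithianes oxidatively and gives 19, so the silylated triketone 18 is never handled.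

**Further compounds**

F1 | step 39 | (Z)-3-iodo-2-methylprop-2-en-1-ol | `OC/C(C)=C\I`
F2 | step 39 | (Z)-3-iodo-2-methylprop-2-enal | `O=C/C(C)=C\I`
F3 | step 39 | methyl (2Z,4Z)-5-iodo-4-methylpenta-2,4-dienoate | `COC(=O)/C=C\C(C)=C/I`
F4 | step 39 | methyl ester of seco acid 65 | `COC(=O)/C=C\C(C)=C/C[C@H](O[Si](C)(C)C(C)(C)C)C[C@@H](O[Si](C)(C)C(C)(C)C)C[C@H](O[Si](C)(C)C(C)(C)C)C[C@@H](O[Si](C)(C)C(C)(C)C)C[C@H](O[Si](C)(C)C(C)(C)C)C[C@@H](O[Si](C)(C)C(C)(C)C)[C@@H](C)[C@H](O[Si](C)(C)C(C)(C)C)/C=C\C[C@H](O[Si](C)(C)C(C)(C)C)CCC[C@H](O[Si](C)(C)C(C)(C)C)CCC[C@H](O[Si](C)(C)C(C)(C)C)CCCCCC/C=C\C[C@@H]([C@@H](C)[C@H](O[Si](C)(C)C(C)(C)C)CCCCC[C@@H](C)O[Si](C)(C)C(C)(C)C)O`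
F5 | step 40 | 1-ethoxyvinyl ester of seco acid 65 | `CCOC(=C)OC(=O)/C=C\C(C)=C/C[C@H](O[Si](C)(C)C(C)(C)C)C[C@@H](O[Si](C)(C)C(C)(C)C)C[C@H](O[Si](C)(C)C(C)(C)C)C[C@@H](O[Si](C)(C)C(C)(C)C)C[C@H](O[Si](C)(C)C(C)(C)C)C[C@@H](O[Si](C)(C)C(C)(C)C)[C@@H](C)[C@H](O[Si](C)(C)C(C)(C)C)/C=C\C[C@H](O[Si](C)(C)C(C)(C)C)CCC[C@H](O[Si](C)(C)C(C)(C)C)CCC[C@H](O[Si](C)(C)C(C)(C)C)CCCCCC/C=C\C[C@@H]([C@@H](C)[C@H](O[Si](C)(C)C(C)(C)C)CCCCC[C@@H](C)O[Si](C)(C)C(C)(C)C)O`
F6 | step 10 | C6–C20 tris-dithiane 7,11,15-triol (6-OPMB; 19,20-bis-OTBS; C9/C13/C17 dithianes) | `COc1ccc(COC[C@H](O)CC2(SCCCS2)C[C@H](O)CC3(SCCCS3)C[C@H](O)CC4(SCCCS4)[C@@H](C)[C@H](O[Si](C)(C)C(C)(C)C)CO[Si](C)(C)C(C)(C)C)cc1`
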